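Cutting the C4–C4a bond of ring B leaves C1 bearing two identical 3,4-dimethoxyphenyl groups. Fused ring A and pendant ring C are the same veratrole unit, and C1 stops being a stereocentre. The route exploits this. Its precursor is a small chiral lactone acetal, 3,4-trans-bis(methoxymethyl)-5-menthyloxybutyrolactone, whose acetal carbon is C1 and whose carbonyl carbon is C4. In one pot, acid attaches two veratroles to C1, which releases the C4 carboxylic acid, and trifluoroacetic anhydride then closes ring B by Friedel-Crafts acylation. The choice between the two diastereotopic aryl groups, steered by C2, creates C1. Hydrogenolysis of the C4 ketone completes a four-step synthesis.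

Key step: step 3

Assumption: butenolide 1, the acetal of 5-hydroxyfuran-2(5H)-one with natural l-menthol, is taken as a purchasable chiral building block.

Numbering: the tetralin numbering of the target is used throughout. C1 carries ring C, C2 and C3 carry the methoxymethyl groups, C4 is the benzylic CH2, C4a and C8a are the fusion carbons of ring A, and ring B is the saturated ring.

Step 1
Reactants: 1 (5R)-5-[(1R,2S,5R)-2-isopropyl-5-methylcyclohexyl]oxyfuran-2(5H)-one; 2 methoxyacetic acid
Product: 3 (4S,5R)-4-(methoxymethyl)-5-(l-menthyloxy)dihydrofuran-2(3H)-one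
Conditions: 2 (1.5 equiv), [Ir(dF(CF3)ppy)2(dtbbpy)]PF6 (1 mol %), K2HPO4, DMF, blue LEDs, rt
Reagents that add atoms: methoxyacetic acid 2, COCC(=O)O
Why: Photoredox decarboxylative Giese addition, in which the carboxylate of 2 is oxidised, loses CO2 and gives the nucleophilic methoxymethyl radical, which adds to the electron-poor lactone C4 (the future C2) on the face anti to the menthyloxy group at the acetal carbon and so sets the 4S centre before reduction and protonation of the α-acyl radical.

Step 2
Reactants: 3 (4S,5R)-4-(methoxymethyl)-5-(l-menthyloxy)dihydrofuran-2(3H)-one; 4 chloromethyl methyl ether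
Product: 6 (3S,4S,5R)-3,4-bis(methoxymethyl)-5-(l-menthyloxy)dihydrofuran-2(3H)-one, via lithium enolate 5 (not isolated)
Conditions: LDA, THF, −78 °C; then MeOCH2Cl, −78 to −40 °C
Reagents that add atoms: chloromethyl methyl ether 4, COCCl
Why: C-alkylation of a lactone lithium enolate with a reactive α-chloro ether, in which the electrophile enters anti to the neighbouring methoxymethyl group and gives the 3,4-trans lactone (sets 3S, the future C3).

Step 3
Reactants: 6 (3S,4S,5R)-3,4-bis(methoxymethyl)-5-(l-menthyloxy)dihydrofuran-2(3H)-one; 7 veratrole (1,2-dimethoxybenzene, two equivalents are incorporated)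
Product: 11 (2S,3S,4R)-4-(3,4-dimethoxyphenyl)-6,7-dimethoxy-2,3-bis(methoxymethyl)-3,4-dihydronaphthalen-1(2H)-one, via aryl lactone 8 (not isolated), via diaryl acid 9 (not isolated), via mixed anhydride 10 (not isolated)
Conditions: 7 (3 equiv), MeSO3H (2 equiv), CF3CO2H/CH2Cl2, 0 °C to rt; then (CF3CO)2O (4 equiv), 0 °C
Reagents that add atoms: veratrole 7, COc1ccccc1OC (twice); trifluoroacetic anhydride, O=C(OC(=O)C(F)(F)F)C(F)(F)F (its atoms appear only in intermediate 10, none in 11)
Why: MeSO3H opens the pseudo-ester acetal of 6 at the acyloxy C1–O bond, veratrole attacks the oxocarbenium ion through its position para to a methoxy group, the benzylic C1–O bond of the resulting lactone 8 ionises again to a 4-alkoxybenzyl cation that takes up the second veratrole and so releases acid 9, and trifluoroacetic anhydride converts 9 into mixed anhydride 10, whose acyl carbon C4 is attacked by C4a of one veratryl ring. The closest known reaction types are the Baeyer bis-arylation of aldehyde equivalents, the acid-mediated conversion of γ-aryl-γ-butyrolactones and arenes into 4-aryl-1-tetralones, and the intramolecular Friedel-Crafts acylation of 4-arylbutanoic acids with trifluoroacetic anhydride. Ring B closes as a six-membered ring by 6-exo-trig attack of the arene on the acyl group. C1 becomes a stereocentre only in this closure: in the chair-like transition state with H1 and H2 anti, both methoxymethyl groups and the spectator aryl group are equatorial, so the C2 centre selects the aryl group that is gauche to C3 and the 1,2-trans centre (4R in 11) should result, while C3, now next to the ketone, sits in its more stable equatorial position. The step needs site selectivity between C1 and C4, secured because C4 stays masked as a lactone until both aryl groups are on C1, and regioselectivity on the arene, secured because the position para to the 3-methoxy group is activated and unhindered, which gives the 6,7-dimethoxy pattern. Attack of the methoxymethyl oxygens on these sp2 electrophiles is reversible and should not divert material, and the intramolecular acylation should outrun acylation of residual veratrole.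

Step 4
Reactants: 11 (2S,3S,4R)-4-(3,4-dimethoxyphenyl)-6,7-dimethoxy-2,3-bis(methoxymethyl)-3,4-dihydronaphthalen-1(2H)-one
Product: 13 phyltetralin, (1R,2S,3S)-1-(3,4-dimethoxyphenyl)-6,7-dimethoxy-2,3-bis(methoxymethyl)-1,2,3,4-tetrahydronaphthalene, via benzylic alcohol 12 (not isolated)
Conditions: H2 (5 bar), Pd/C, AcOH, 40 °C
Reagents that add atoms: none
Why: Catalytic hydrogenolysis of an electron-rich aryl ketone through its benzylic alcohol, in which the C4–O bond para to a methoxy group is cleaved on palladium while the aliphatic methyl ethers and the three stereocentres, none of which takes part, are left as they are.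

Compound list
1 | (5R)-5-[(1R,2S,5R)-2-isopropyl-5-methylcyclohexyl]oxyfuran-2(5H)-one | O=C1O[C@@H](O[C@@H]2C[C@H](C)CC[C@H]2C(C)C)C=C1 | starting material
2 | methoxyacetic acid | COCC(=O)O | starting material
3 | (4S,5R)-4-(methoxymethyl)-5-(l-menthyloxy)dihydrofuran-2(3H)-one | O=C1O[C@@H](O[C@@H]2C[C@H](C)CC[C@H]2C(C)C)[C@H](COC)C1 | intermediate
4 | chloromethyl methyl ether | COCCl | starting material
5 | lithium enolate of 3 (lithium 2-oxido-4,5-dihydrofuran, 4S,5R) | [Li+].[O-]C1=C[C@@H](COC)[C@H](O[C@@H]2C[C@H](C)CC[C@H]2C(C)C)O1 | intermediate
6 | (3S,4S,5R)-3,4-bis(methoxymethyl)-5-(l-menthyloxy)dihydrofuran-2(3H)-one | O=C1O[C@@H](O[C@@H]2C[C@H](C)CC[C@H]2C(C)C)[C@H](COC)[C@H]1COC | intermediate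
7 | veratrole (1,2-dimethoxybenzene) | COc1ccccc1OC | starting material
8 | (3S,4S)-5-(3,4-dimethoxyphenyl)-3,4-bis(methoxymethyl)dihydrofuran-2(3H)-one (either epimer at the aryl-bearing carbon, a centre that is erased on ionisation) | O=C1OC(c2ccc(OC)c(OC)c2)[C@H](COC)[C@H]1COC | intermediate
9 | (2S,3S)-4,4-bis(3,4-dimethoxyphenyl)-2,3-bis(methoxymethyl)butanoic acid | COC[C@@H](C(=O)O)[C@H](C(c1ccc(OC)c(OC)c1)c1ccc(OC)c(OC)c1)COC | intermediate
10 | (2S,3S)-4,4-bis(3,4-dimethoxyphenyl)-2,3-bis(methoxymethyl)butanoic trifluoroacetic anhydride | COC[C@@H](C(=O)OC(=O)C(F)(F)F)[C@H](C(c1ccc(OC)c(OC)c1)c1ccc(OC)c(OC)c1)COC | intermediate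
11 | (2S,3S,4R)-4-(3,4-dimethoxyphenyl)-6,7-dimethoxy-2,3-bis(methoxymethyl)-3,4-dihydronaphthalen-1(2H)-one | COC[C@H]1C(=O)c2cc(OC)c(OC)cc2[C@@H](c2ccc(OC)c(OC)c2)[C@@H]1COC | intermediate
12 | (2S,3S,4R)-4-(3,4-dimethoxyphenyl)-6,7-dimethoxy-2,3-bis(methoxymethyl)-1,2,3,4-tetrahydronaphthalen-1-ol (carbinol epimers) | COC[C@H]1C(O)c2cc(OC)c(OC)cc2[C@@H](c2ccc(OC)c(OC)c2)[C@@H]1COC | intermediate
13 | phyltetralin, (1R,2S,3S)-1-(3,4-dimethoxyphenyl)-6,7-dimethoxy-2,3-bis(methoxymethyl)-1,2,3,4-tetrahydronaphthalene | COC[C@H]1Cc2cc(OC)c(OC)cc2[C@@H](c2ccc(OC)c(OC)c2)[C@@H]1COC | target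

Total step count: 4. Longest linear sequence: 4 steps (1, 3, 6, 11, 13).

Steps most likely to fail

**Step 3 (key step).**
- Proton loss from the C1 oxocarbenium ion or benzylic cation next to C2 would erode the C2 configuration.
- The released menthol may alkylate veratrole.
- The activated acyl group may be captured by the C2 methoxymethyl oxygen, followed by demethylation.
- The β-methoxy ketone may lose methanol under acid.
- The discrimination between the two aryl groups may be weak.

The fallback sets out from 6 and comes back at 11. It replaces the one-pot cascade on the menthyl acetal with a staged sequence in which each cationic event has its own mild promoter. Aqueous trifluoroacetic acid hydrolyses the acetal to the pseudo-acid (3S,4S)-5-hydroxy-3,4-bis(methoxymethyl)dihydrofuran-2(3H)-one F1, and the menthol is removed. The pseudo-acid is bis-arylated with veratrole under catalytic Bi(OTf)3 in nitromethane. Acid 9 is now isolated by extraction into base and freed from veratrole. It is then cyclised on its own with trifluoroacetic anhydride in CH2Cl2 at 0 °C, with no strong acid present, to give 11.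

**Step 1.**
- Oxidation of a primary alkoxyacetate may be slow.
- The butenolide may be reduced or oligomerised.
- The base may epimerise the acetal carbon through the 2-oxyfuran anion.
- Facial selectivity may be incomplete.

The fallback sets out from 1 and comes back at 3. It changes the radical source to hydrogen-atom abstraction. Benzophenone-sensitised irradiation of 1 in methanol adds the hydroxymethyl radical anti to the menthyloxy group and gives (4S,5R)-4-(hydroxymethyl)-5-(l-menthyloxy)dihydrofuran-2(3H)-one F2. Its primary alcohol is then methylated under non-basic conditions with MeI and Ag2O to give 3.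

**Step 4.**
- The reduction may stall at the benzylic alcohol.
- Acid-promoted dehydration towards the 1,2-dihydronaphthalene would scramble C3.
- Methanol may be lost from the β-methoxy ketone before reduction.

The fallback sets out from 11 and comes back at 13. It removes the oxygen by a neutral radical path (Barton-McCombie deoxygenation). NaBH4 in methanol gives alcohol 12, now isolated. NaH, CS2 and MeI convert it into O-[(2S,3S,4R)-4-(3,4-dimethoxyphenyl)-6,7-dimethoxy-2,3-bis(methoxymethyl)-1,2,3,4-tetrahydronaphthalen-1-yl] S-methyl carbonodithioate F3. Bu3SnH with AIBN in refluxing toluene then gives 13.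

Further compounds
F1 | step 3 | (3S,4S)-5-hydroxy-3,4-bis(methoxymethyl)dihydrofuran-2(3H)-one | O=C1OC(O)[C@H](COC)[C@H]1COC
F2 | step 1 | (4S,5R)-4-(hydroxymethyl)-5-(l-menthyloxy)dihydrofuran-2(3H)-one | O=C1O[C@@H](O[C@@H]2C[C@H](C)CC[C@H]2C(C)C)[C@H](CO)C1
F3 | step 4 | O-[(2S,3S,4R)-4-(3,4-dimethoxyphenyl)-6,7-dimethoxy-2,3-bis(methoxymethyl)-1,2,3,4-tetrahydronaphthalen-1-yl] S-methyl carbonodithioate | COC[C@H]1C(OC(=S)SC)c2cc(OC)c(OC)cc2[C@@H](c2ccc(OC)c(OC)c2)[C@@H]1COC
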